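**Plan**

- Core numbering: C1 (lactone C=O), O2, C3 (guaiacyl), C3a, C4 (CH2), O5, C6 (catechol), C6a. Ring A is the lactone (C1, O2, C3, C3a, C6a) and ring B the tetrahydrofuran (C3a, C4, O5, C6, C6a).
- Enabling feature: C4 is a methylene flanked by O5 and C3a, and C3 is a p-oxygenated benzylic carbon next to C3a that can hold a cation within reach of the C1 carboxyl on C6a. An O5=C4 oxocarbenium ion, a C3a=C3 styrene and the C1 carboxylate are therefore poised for two consecutive closures.
- Retrosynthesis: after desilylation, C4–C3a and O2–C3 are cut together, leading to a 5,6-cis 1,3-dioxan-4-one (C1–O–C4–O5 acylal) with the C6 aryl and C6a styryl groups. The acylal is cut to formaldehyde and a syn β-hydroxy acid, and C6–C6a is cut by an aldol to bis-silylated 3,4-dihydroxybenzaldehyde and an (E)-4-arylbut-3-enoyl oxazolidinone made from silylated vanillin by Wittig olefination.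
- Forward order: Wittig and aldol join the chain, the dioxanone is closed as a temporary ring, ring B and then ring A arise in one Lewis-acid cascade, and buffered fluoride frees the three phenols.
- Stereochemistry: C6 and C6a come from the Evans syn-aldol with (S)-4-benzyloxazolidin-2-one. C3a and C3 are set in the cascade, relayed from C6a (cis ring fusion) and from the (E)-alkene and convex face (exo aryl at C3).

Key step: step 8

Remark: aryl triisopropylsilyl ethers are assumed inert to LiOOH at 0 °C and to TMSOTf at low temperature; formaldehyde is used as paraformaldehyde.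

**Route**

Step 1
Reactants: 1 vanillin
Product: 2 3-methoxy-4-(triisopropylsilyloxy)benzaldehyde
Conditions: TIPSCl, imidazole, DMF, rt
Reagents that add atoms: triisopropylsilyl chloride (TIPSCl), CC(C)[Si](Cl)(C(C)C)C(C)C
Why: Imidazole-promoted silyl ether formation on a phenol is routine, and the bulky aryl silyl ether should survive the base, boron triflate and TMSOTf used later.

Step 2
Reactants: 2 3-methoxy-4-(triisopropylsilyloxy)benzaldehyde; 3 (2-carboxyethyl)triphenylphosphonium bromide
Product: 5 (E)-4-[3-methoxy-4-(triisopropylsilyloxy)phenyl]but-3-enoic acid, via carboxylate ylide 4 (not isolated)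
Conditions: 3, NaN(SiMe3)2 (2.1 equiv), THF, 0 °C; then 2, −78 °C → rt; 1 M HCl work-up
Reagents that add atoms: none
Why: Wittig olefination with the carboxylate-bearing ylide is expected to give mainly the (E)-styrene-conjugated β,γ-unsaturated acid from an aromatic aldehyde, and crystallisation of the acid should remove any (Z) isomer.

Step 3
Reactants: 5 (E)-4-[3-methoxy-4-(triisopropylsilyloxy)phenyl]but-3-enoic acid; 6 (S)-4-benzyloxazolidin-2-one
Product: 8 (S)-4-benzyl-3-{(E)-4-[3-methoxy-4-(triisopropylsilyloxy)phenyl]but-3-enoyl}oxazolidin-2-one, via mixed pivalic anhydride 7 (not isolated)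
Conditions: PivCl, Et3N, THF, −20 °C; then LiCl, 6, −20 °C → rt
Reagents that add atoms: none
Why: N-acylation of the oxazolidinone through the mixed pivalic anhydride (LiCl/Et3N variant) should occur at the unhindered acyl carbonyl, and the double bond should stay in conjugation with the arene.

Step 4
Reactants: 9 3,4-dihydroxybenzaldehyde
Product: 10 3,4-bis(triisopropylsilyloxy)benzaldehyde
Conditions: TIPSCl (2.5 equiv), imidazole, DMF, rt → 40 °C
Reagents that add atoms: triisopropylsilyl chloride (TIPSCl), CC(C)[Si](Cl)(C(C)C)C(C)C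
Why: Twofold imidazole-promoted silylation of the catechol (silyl ether formation) should mask both phenols with the same fluoride-labile group used on the other ring.

Step 5
Reactants: 8 (S)-4-benzyl-3-{(E)-4-[3-methoxy-4-(triisopropylsilyloxy)phenyl]but-3-enoyl}oxazolidin-2-one; 10 3,4-bis(triisopropylsilyloxy)benzaldehyde
Product: 13 (S)-4-benzyl-3-[(2S,3E)-2-{(S)-[3,4-bis(triisopropylsilyloxy)phenyl](hydroxy)methyl}-4-[3-methoxy-4-(triisopropylsilyloxy)phenyl]but-3-enoyl]oxazolidin-2-one, via boron dienolate 11 (not isolated), via boron aldolate 12 (not isolated)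
Conditions: Bu2BOTf, iPr2NEt, CH2Cl2, −78 → 0 °C; then 10, −78 → 0 °C; pH 7 buffer, MeOH, H2O2, 0 °C
Reagents that add atoms: none
Why: In this Evans syn-aldol the (Z)-boron dienolate should react at its α-carbon through a Zimmerman–Traxler chair on the face opposite the benzyl group of the dipole-opposed oxazolidinone, setting C6a (S) and C6 (S) of the target in the syn relationship.

Step 6
Reactants: 13 the syn-aldol imide
Product: 15 (2S,3E)-2-{(S)-[3,4-bis(triisopropylsilyloxy)phenyl](hydroxy)methyl}-4-[3-methoxy-4-(triisopropylsilyloxy)phenyl]but-3-enoic acid, via lithium peroxycarboxylate 14 (not isolated)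
Conditions: LiOH, H2O2, THF/H2O (3:1), 0 °C; Na2SO3; 1 M HCl to pH 3
Reagents that add atoms: hydrogen peroxide (acting as LiOOH), OO
Why: LiOOH cleavage of the N-acyl oxazolidinone attacks the exocyclic carbonyl selectively, and the weakly basic hydroperoxide at 0 °C should leave the α-stereocentre, the aldol linkage and the aryl silyl ethers intact.

Step 7
Reactants: 15 the syn β-hydroxy acid; 16 formaldehyde (as paraformaldehyde)
Product: 17 (5S,6S)-6-[3,4-bis(triisopropylsilyloxy)phenyl]-5-{(E)-2-[3-methoxy-4-(triisopropylsilyloxy)phenyl]ethenyl}-1,3-dioxan-4-one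
Conditions: (CH2O)n, PPTS (cat.), 4 Å MS, benzene, 50 °C
Reagents that add atoms: none
Why: Acid-catalysed acetalisation of a β-hydroxy acid with formaldehyde (1,3-dioxan-4-one formation) closes the six-membered acylal without touching either stereocentre, and the weak pyridinium acid should not ionise the product further.

Step 8
Reactants: 17 the 5,6-cis dioxanone
Product: 20 (3S,3aR,6S,6aS)-6-[3,4-bis(triisopropylsilyloxy)phenyl]-3-[3-methoxy-4-(triisopropylsilyloxy)phenyl]tetrahydro-1H,3H-furo[3,4-c]furan-1-one, via oxocarbenium silyl ester 18 (not isolated), via benzylic cation 19 (not isolated)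
Conditions: TMSOTf (0.3 equiv), 2,6-di-tert-butyl-4-methylpyridine (0.4 equiv), CH2Cl2, −78 → −30 °C
Reagents that add atoms: none
Why: Proposed new method: TMSOTf silylates the lactone carbonyl of 17 and the acylal C–O bond breaks to give trimethylsilyl ester 18 with a methylene oxocarbenium ion at O5=C4, which the styrene attacks through C3a (C4–C3a bond) to give the p-silyloxybenzylic C3 cation 19; the carbonyl oxygen of the silyl ester then bonds to C3 (O2–C3) and TMSOTf is released, so the promoter turns over. The closest known reaction types are Prins cyclisations of aryl-terminated homoallylic alcohols and acetals that close tetrahydrofurans through a benzylic cation, and Lewis-acid openings of 1,3-dioxan-4-ones by π-nucleophiles; ending the cascade with the carboxylate freed in the ionisation is the untested part. Ring B closes 5-exo-trig with respect to the styrene (the O5=C4 unit lies inside the new ring), and ring A closes by 5-exo attack of the carboxyl oxygen on the cationic C3. C3a is controlled by C6a: only the alkene rotamer that holds the silyl ester over C3 gives a cation with C3 cis to C1 that can lactonise (and can be assisted by the carbonyl as charge builds up), while the trans cation can only revert by Grob-type retro-Prins cleavage; C3 is set by anti addition across the (E)-alkene, which places the aryl group on the convex face, and reversible ionisation of the benzylic C3–O2 bond would lead to the same, more stable exo isomer. The step needs bond formation at C3a (five-membered ring) and not at C3 (six-membered ring or 2-oxonia-Cope shift), and ionisation of the acylal and not of the benzylic C6–O5 bond; the p-silyloxy group on the guaiacyl ring polarises the styrene so that C3a is the nucleophilic carbon, and the silicon-activated acyloxy group is the better leaving group at −78 °C, with the hindered pyridine removing adventitious TfOH.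

Step 9
Reactants: 20 the tris(triisopropylsilyl) ether
Product: 21 (3S,3aR,6S,6aS)-6-(3,4-dihydroxyphenyl)-3-(4-hydroxy-3-methoxyphenyl)tetrahydro-1H,3H-furo[3,4-c]furan-1-one
Conditions: Bu4NF (3.5 equiv), AcOH (4 equiv), THF, 0 °C
Reagents that add atoms: none
Why: Fluoride cleavage of aryl silyl ethers is fast, and the acetic acid buffer should keep the phenols protonated so that neither p-hydroxybenzylic C–O bond (C3–O2, C6–O5) opens through a quinone methide and no stereocentre is touched.

**Compound list**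

1 | vanillin | COc1cc(C=O)ccc1O | starting material
2 | 3-methoxy-4-(triisopropylsilyloxy)benzaldehyde | COc1cc(C=O)ccc1O[Si](C(C)C)(C(C)C)C(C)C | intermediate
3 | (2-carboxyethyl)triphenylphosphonium bromide | OC(=O)CC[P+](c1ccccc1)(c1ccccc1)c1ccccc1.[Br-] | starting material
4 | sodium 3-(triphenylphosphoranylidene)propanoate (carboxylate ylide) | [Na+].[O-]C(=O)CC=P(c1ccccc1)(c1ccccc1)c1ccccc1 | intermediate
5 | (E)-4-[3-methoxy-4-(triisopropylsilyloxy)phenyl]but-3-enoic acid | COc1cc(/C=C/CC(=O)O)ccc1O[Si](C(C)C)(C(C)C)C(C)C | intermediate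
6 | (S)-4-benzyloxazolidin-2-one | O=C1N[C@@H](Cc2ccccc2)CO1 | starting material
7 | mixed anhydride of acid 5 and pivalic acid | COc1cc(/C=C/CC(=O)OC(=O)C(C)(C)C)ccc1O[Si](C(C)C)(C(C)C)C(C)C | intermediate
8 | (S)-4-benzyl-3-{(E)-4-[3-methoxy-4-(triisopropylsilyloxy)phenyl]but-3-enoyl}oxazolidin-2-one | COc1cc(/C=C/CC(=O)N2[C@@H](Cc3ccccc3)COC2=O)ccc1O[Si](C(C)C)(C(C)C)C(C)C | intermediate
9 | 3,4-dihydroxybenzaldehyde | O=Cc1ccc(O)c(O)c1 | starting material
10 | 3,4-bis(triisopropylsilyloxy)benzaldehyde | O=Cc1ccc(O[Si](C(C)C)(C(C)C)C(C)C)c(O[Si](C(C)C)(C(C)C)C(C)C)c1 | intermediate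
11 | (Z)-O-dibutylboryl dienolate of imide 8 | CCCCB(CCCC)O/C(=C\C=C\c1ccc(O[Si](C(C)C)(C(C)C)C(C)C)c(OC)c1)N1[C@@H](Cc2ccccc2)COC1=O | intermediate
12 | O-dibutylboryl aldolate of imide 13 | CCCCB(CCCC)O[C@H](c1ccc(O[Si](C(C)C)(C(C)C)C(C)C)c(O[Si](C(C)C)(C(C)C)C(C)C)c1)[C@@H](C(=O)N1[C@@H](Cc2ccccc2)COC1=O)/C=C/c1ccc(O[Si](C(C)C)(C(C)C)C(C)C)c(OC)c1 | intermediate
13 | (S)-4-benzyl-3-[(2S,3E)-2-{(S)-[3,4-bis(triisopropylsilyloxy)phenyl](hydroxy)methyl}-4-[3-methoxy-4-(triisopropylsilyloxy)phenyl]but-3-enoyl]oxazolidin-2-one (syn aldol) | O[C@H](c1ccc(O[Si](C(C)C)(C(C)C)C(C)C)c(O[Si](C(C)C)(C(C)C)C(C)C)c1)[C@@H](C(=O)N1[C@@H](Cc2ccccc2)COC1=O)/C=C/c1ccc(O[Si](C(C)C)(C(C)C)C(C)C)c(OC)c1 | intermediate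
14 | lithium peroxycarboxylate corresponding to acid 15 | O[C@H](c1ccc(O[Si](C(C)C)(C(C)C)C(C)C)c(O[Si](C(C)C)(C(C)C)C(C)C)c1)[C@@H](C(=O)O[O-])/C=C/c1ccc(O[Si](C(C)C)(C(C)C)C(C)C)c(OC)c1.[Li+] | intermediate
15 | (2S,3E)-2-{(S)-[3,4-bis(triisopropylsilyloxy)phenyl](hydroxy)methyl}-4-[3-methoxy-4-(triisopropylsilyloxy)phenyl]but-3-enoic acid | O[C@H](c1ccc(O[Si](C(C)C)(C(C)C)C(C)C)c(O[Si](C(C)C)(C(C)C)C(C)C)c1)[C@@H](C(=O)O)/C=C/c1ccc(O[Si](C(C)C)(C(C)C)C(C)C)c(OC)c1 | intermediate
16 | formaldehyde (used as paraformaldehyde) | C=O | starting material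
17 | (5S,6S)-6-[3,4-bis(triisopropylsilyloxy)phenyl]-5-{(E)-2-[3-methoxy-4-(triisopropylsilyloxy)phenyl]ethenyl}-1,3-dioxan-4-one (5,6-cis) | O=C1OCO[C@H](c2ccc(O[Si](C(C)C)(C(C)C)C(C)C)c(O[Si](C(C)C)(C(C)C)C(C)C)c2)[C@@H]1/C=C/c1ccc(O[Si](C(C)C)(C(C)C)C(C)C)c(OC)c1 | intermediate
18 | O5=C4 methylene oxocarbenium triflate carrying the C1 trimethylsilyl ester | C=[O+][C@H](c1ccc(O[Si](C(C)C)(C(C)C)C(C)C)c(O[Si](C(C)C)(C(C)C)C(C)C)c1)[C@@H](C(=O)O[Si](C)(C)C)/C=C/c1ccc(O[Si](C(C)C)(C(C)C)C(C)C)c(OC)c1.[O-]S(=O)(=O)C(F)(F)F | intermediate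
19 | C3 benzylic cation (triflate) of the 2,3-trans-3,4-cis tetrahydrofuran trimethylsilyl ester | COc1cc([CH+][C@H]2CO[C@H](c3ccc(O[Si](C(C)C)(C(C)C)C(C)C)c(O[Si](C(C)C)(C(C)C)C(C)C)c3)[C@H]2C(=O)O[Si](C)(C)C)ccc1O[Si](C(C)C)(C(C)C)C(C)C.[O-]S(=O)(=O)C(F)(F)F | intermediate
20 | (3S,3aR,6S,6aS)-6-[3,4-bis(triisopropylsilyloxy)phenyl]-3-[3-methoxy-4-(triisopropylsilyloxy)phenyl]tetrahydro-1H,3H-furo[3,4-c]furan-1-one | COc1cc([C@H]2OC(=O)[C@H]3[C@@H]2CO[C@@H]3c2ccc(O[Si](C(C)C)(C(C)C)C(C)C)c(O[Si](C(C)C)(C(C)C)C(C)C)c2)ccc1O[Si](C(C)C)(C(C)C)C(C)C | intermediate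
21 | (3S,3aR,6S,6aS)-6-(3,4-dihydroxyphenyl)-3-(4-hydroxy-3-methoxyphenyl)tetrahydro-1H,3H-furo[3,4-c]furan-1-one | COc1cc([C@H]2OC(=O)[C@H]3[C@@H]2CO[C@@H]3c2ccc(O)c(O)c2)ccc1O | target

**Count**

Total steps: 9. Longest linear sequence: 8 steps (steps 1, 2, 3, 5, 6, 7, 8, 9, from vanillin).

**Steps most likely to fail**

Step 8. The acylal may ionise too slowly with TMSOTf, or the benzylic cation may be drained by elimination or by bonding at C3 (2-oxonia-Cope shift) before the silyl ester closes the lactone.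

Step 7. The protic acid at 50 °C may ionise the electron-rich benzylic carbinol (epimerisation at C6, retro-aldol cleavage), or may start the cyclisation cascade before the dioxanone can be isolated. The fallback builds the acylal by alkylation without acid. It sets out from hydroxy acid 15: chloromethyl chlorosulfate, NaHCO3 and Bu4NHSO4 in CH2Cl2/H2O should give chloromethyl ester F1, and NaI/iPr2NEt in MeCN should close the ring by intramolecular O-alkylation of the C6 hydroxyl (6-exo-tet), rejoining the route at 17.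

Step 6. The lithium alkoxide of the aldol may fragment by retro-aldol reaction (driven by the conjugated dienolate and the electron-rich aldehyde), and epimerisation at C6a or loss of an aryl silyl ether may accompany it. The fallback removes the free hydroxyl before the cleavage. It sets out from imide 13: TESOTf/2,6-lutidine in CH2Cl2 should give triethylsilyl ether F2, LiOH/H2O2 in THF/H2O at 0 °C should then give silyloxy acid F3, and AcOH/THF/H2O should remove the alkyl triethylsilyl group while the acid-stable aryl silyl ethers stay, rejoining the route at 15.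

**Further compounds**

F1 | step 7 | chloromethyl (2S,3E)-2-{(S)-[3,4-bis(triisopropylsilyloxy)phenyl](hydroxy)methyl}-4-[3-methoxy-4-(triisopropylsilyloxy)phenyl]but-3-enoate | O[C@H](c1ccc(O[Si](C(C)C)(C(C)C)C(C)C)c(O[Si](C(C)C)(C(C)C)C(C)C)c1)[C@@H](C(=O)OCCl)/C=C/c1ccc(O[Si](C(C)C)(C(C)C)C(C)C)c(OC)c1
F2 | step 6 | (S)-4-benzyl-3-[(2S,3E)-2-{(S)-[3,4-bis(triisopropylsilyloxy)phenyl](triethylsilyloxy)methyl}-4-[3-methoxy-4-(triisopropylsilyloxy)phenyl]but-3-enoyl]oxazolidin-2-one | CC[Si](CC)(CC)O[C@H](c1ccc(O[Si](C(C)C)(C(C)C)C(C)C)c(O[Si](C(C)C)(C(C)C)C(C)C)c1)[C@@H](C(=O)N1[C@@H](Cc2ccccc2)COC1=O)/C=C/c1ccc(O[Si](C(C)C)(C(C)C)C(C)C)c(OC)c1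
F3 | step 6 | (2S,3E)-2-{(S)-[3,4-bis(triisopropylsilyloxy)phenyl](triethylsilyloxy)methyl}-4-[3-methoxy-4-(triisopropylsilyloxy)phenyl]but-3-enoic acid | CC[Si](CC)(CC)O[C@H](c1ccc(O[Si](C(C)C)(C(C)C)C(C)C)c(O[Si](C(C)C)(C(C)C)C(C)C)c1)[C@@H](C(=O)O)/C=C/c1ccc(O[Si](C(C)C)(C(C)C)C(C)C)c(OC)c1
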